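**Retrosynthetic overview**

1. Hidden symmetry: the target is a 6,6'-linked pair of 2,2-dimethyl-2H-chromenes that differ only at C8 (OH on the ring B half, prenyl at C8' on the ring A half). If both C8 substituents are traced back to C–B bonds, the skeleton becomes C2-symmetric.
2. Key disconnection, made in both halves at once: the two aryl bonds of each pyran ring (C4–C4a and O1–C8a) are cut together. This leaves a biaryl bis(aryne) equivalent and two molecules of prenal; forward, an aryne/enal [2+2], 4π ring-opening, oxa-6π cascade closes both pyran rings in one flask.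
3. Enabling feature: on each benzene ring O1 (on C8a) sits ortho to the C8 substituent, so a boryl group at C8 can steer the aldehyde oxygen onto C8a of the C8a≡C4a aryne; C2 with its two methyl groups is the β-carbon of prenal. Boron later leaves as OH (ring B) and by C–C coupling to prenyl (ring A).
4. Order of ring formation: both benzene rings are bought as 4,4'-biphenol; two directed ortho-metalations and a triflation give the bis(aryne) precursor (SiMe3 as trigger, Bpin as director); both pyran rings form together in step 5; the halves are differentiated last (mono-prenylation, then boronate oxidation).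

Key step: step 5

Remark on the chemistry: the target has no stereocentre and its biaryl axis carries no ortho substituents, so no stereocontrol is needed; the benzoxetes 15 and 19 are racemic transients.
Abbreviation: Bpin = 4,4,5,5-tetramethyl-1,3,2-dioxaborolan-2-yl.

**Route**

Step 1
Reactants: 1 4,4'-biphenol ([1,1'-biphenyl]-4,4'-diol)
Product: 2 [1,1'-biphenyl]-4,4'-diyl bis(N-isopropylcarbamate)
Conditions: i-PrNCO (2.4 equiv), Et3N (0.2 equiv), THF, 23 °C
Reagents that add atoms: isopropyl isocyanate, CC(C)N=C=O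
Why: Base-catalysed addition of both phenol O–H groups to the isocyanate (carbamoylation) should be clean and installs a directing group for ortho-lithiation that can later be removed with a mild amine.

Step 2
Reactants: 2 [1,1'-biphenyl]-4,4'-diyl bis(N-isopropylcarbamate)
Product: 6 3,3'-bis(trimethylsilyl)-[1,1'-biphenyl]-4,4'-diyl bis(N-isopropylcarbamate), via N-silyl bis(carbamate) 3 (not isolated), via dilithio species 4 (not isolated), via N-tert-butyldimethylsilyl bis(arylsilane) 5 (not isolated)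
Conditions: TBSOTf (2.2 equiv), TMEDA, Et2O/THF, 0 → 23 °C; n-BuLi (4.4 equiv), TMEDA, −78 °C; TMSCl, −78 → 23 °C; 1 M HCl work-up
Reagents that add atoms: chlorotrimethylsilane, C[Si](C)(C)Cl
Why: After in situ N-silylation masks the N–H, each O-carbamate directs lithiation to its ortho position (directed ortho-metalation) independently on the two rings, TMSCl traps the aryllithium, and the N–Si bond is hydrolysed on acidic work-up.

Step 3
Reactants: 6 3,3'-bis(trimethylsilyl)-[1,1'-biphenyl]-4,4'-diyl bis(N-isopropylcarbamate)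
Product: 10 3,3'-bis(Bpin)-5,5'-bis(trimethylsilyl)-[1,1'-biphenyl]-4,4'-diyl bis(N-isopropylcarbamate), via N-trimethylsilyl bis(arylsilane) 7 (not isolated), via second dilithio species 8 (not isolated), via bis(borate) ate complex 9 (not isolated)
Conditions: TMSOTf (2.2 equiv), TMEDA, Et2O/THF, 0 → 23 °C; n-BuLi (4.4 equiv), TMEDA, −78 °C; i-PrOBpin, −78 → 0 °C; 1 M HCl, 0 °C (brief)
Reagents that add atoms: 2-isopropoxy-4,4,5,5-tetramethyl-1,3,2-dioxaborolane, CC(C)OB1OC(C)(C)C(C)(C)O1
Why: The N–H is masked here as the more labile N–SiMe3 group, which a brief cold acid wash should remove without endangering the new C–B bonds; the second directed ortho-metalation can then only occur at the remaining position ortho to each carbamate (the other is blocked by SiMe3), and borate trapping of the aryllithium followed by loss of isopropoxide gives the arylboronate.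

Step 4
Reactants: 10 3,3'-bis(Bpin)-5,5'-bis(trimethylsilyl)-[1,1'-biphenyl]-4,4'-diyl bis(N-isopropylcarbamate)
Product: 12 3,3'-bis(Bpin)-5,5'-bis(trimethylsilyl)-[1,1'-biphenyl]-4,4'-diyl bis(trifluoromethanesulfonate), via bis(phenol) 11 (not isolated)
Conditions: Et2NH (3 equiv), DBU (4 equiv), MeCN, 40 °C; then PhNTf2 (3 equiv), 40 → 60 °C
Reagents that add atoms: N-phenylbis(trifluoromethanesulfonimide), O=S(=O)(N(c1ccccc1)S(=O)(=O)C(F)(F)F)C(F)(F)F
Why: Amine-induced E1cB cleavage of the N-monoalkyl carbamate (isopropyl isocyanate is expelled and trapped by Et2NH as the urea) frees each phenoxide, which is O-sulfonylated in the same flask by PhNTf2.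

Step 5
Reactants: 12 3,3'-bis(Bpin)-5,5'-bis(trimethylsilyl)-[1,1'-biphenyl]-4,4'-diyl bis(trifluoromethanesulfonate); 13 3-methylbut-2-enal (prenal)
Product: 21 2,2,2',2'-tetramethyl-8,8'-bis(Bpin)-2H,2'H-6,6'-bichromene, via aryne 14 (not isolated), via benzoxete 15 (not isolated), via o-quinone methide 16 (not isolated), via mono-chromene 17 (not isolated), via second aryne 18 (not isolated), via second benzoxete 19 (not isolated), via second o-quinone methide 20 (not isolated)
Conditions: 13 (10 equiv), CsF (6 equiv), MeCN, 25 → 50 °C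
Reagents that add atoms: none
Why: Proposed new method: CsF removes Me3Si from C4a of one ring of 12 and triflate leaves from C8a; the 3-borylaryne 14 adds prenal across its C=O bond in a polar [2+2] (carbonyl O to C8a, aldehyde C to C4a) to benzoxete 15, which opens by retro-4π electrocyclization to o-quinone methide 16 and closes by thermal oxa-6π electrocyclization onto the Me2C terminus to 17, and the same sequence on the second ring (18 to 20) gives 21, so that C4–C4a and O1–C8a of each pyran ring come from one aryne. The closest known reaction type is the annulation of arynes from o-silylaryl triflates with α,β-unsaturated aldehydes to 2H-chromenes; new are the boryl-controlled orientation and the twofold run on one biaryl. Ring closures: the transient oxete ring by asynchronous formal [2+2] cycloaddition with the O–C8a bond leading, each pyran ring by disrotatory 6π electrocyclization of the (Z)-dienone. No stereocentre has to be set, because the sp3 CH of the benzoxete is lost on ring opening and C2 carries two methyl groups. The step needs the oxygen at C8a and not at C4a: the C8 boryl group, a σ-donor that becomes stronger as its reversible fluoride adduct, distorts the aryne so that the nucleophilic carbonyl oxygen attacks the carbon next to boron while the bulkier CH terminus bonds at the remote C4a, in line with the ortho-selective amine additions known for 3-boryl- and 3-silylarynes and opposite to what an 8-alkoxy group would give. Chemoselectivity rests on the strong Si–F bond (fluoride triggers at silicon, not at boron) and on excess prenal, which should outrun ene and oligomerization pathways of the aryne.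

Step 6
Reactants: 21 2,2,2',2'-tetramethyl-8,8'-bis(Bpin)-2H,2'H-6,6'-bichromene; 22 prenyl bromide (1-bromo-3-methylbut-2-ene)
Product: 23 2,2,2',2'-tetramethyl-8-(3-methylbut-2-en-1-yl)-8'-(Bpin)-2H,2'H-6,6'-bichromene
Conditions: 22 (0.6 equiv), Pd(PPh3)4 (5 mol %), K2CO3, THF/H2O, 60 °C; unreacted 21 recovered and recycled
Reagents that add atoms: none
Why: Suzuki–Miyaura coupling of the arylboronate through a π-prenylpalladium intermediate should deliver the linear prenyl group by reductive elimination at the unsubstituted allyl terminus, and sub-stoichiometric prenyl bromide should favour mono-coupling on this C2-symmetric substrate.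

Step 7
Reactants: 23 2,2,2',2'-tetramethyl-8-(3-methylbut-2-en-1-yl)-8'-(Bpin)-2H,2'H-6,6'-bichromene
Product: 24 2,2,2',2'-tetramethyl-8'-(3-methylbut-2-en-1-yl)-2H,2'H-[6,6'-bichromen]-8-ol (target CNP0158232.0)
Conditions: Me3NO (3 equiv), THF, 25 → 50 °C; aqueous work-up
Reagents that add atoms: trimethylamine N-oxide, C[N+](C)(C)[O-]
Why: Oxidation of the aryl–boron bond by the amine N-oxide (boronate oxidation with 1,2-shift of the aryl group from boron to oxygen, then hydrolysis of the borate) should give the phenol while leaving the two chromene alkenes and the prenyl alkene untouched.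

**Compound list**

1 | 4,4'-biphenol | Oc1ccc(cc1)-c1ccc(O)cc1 | starting material
2 | [1,1'-biphenyl]-4,4'-diyl bis(N-isopropylcarbamate) | CC(C)NC(=O)Oc1ccc(cc1)-c1ccc(OC(=O)NC(C)C)cc1 | intermediate
3 | N,N'-bis(tert-butyldimethylsilyl) derivative of 2 (not isolated) | CC(C)N(C(=O)Oc1ccc(cc1)-c1ccc(OC(=O)N(C(C)C)[Si](C)(C)C(C)(C)C)cc1)[Si](C)(C)C(C)(C)C | intermediate
4 | 3,3'-dilithio derivative of 3, Li ortho to each carbamate oxygen (not isolated) | CC(C)N(C(=O)Oc1ccc(cc1[Li])-c1ccc(OC(=O)N(C(C)C)[Si](C)(C)C(C)(C)C)c([Li])c1)[Si](C)(C)C(C)(C)C | intermediate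
5 | 3,3'-bis(trimethylsilyl)-[1,1'-biphenyl]-4,4'-diyl bis(N-tert-butyldimethylsilyl-N-isopropylcarbamate) (not isolated) | CC(C)N(C(=O)Oc1ccc(cc1[Si](C)(C)C)-c1ccc(OC(=O)N(C(C)C)[Si](C)(C)C(C)(C)C)c([Si](C)(C)C)c1)[Si](C)(C)C(C)(C)C | intermediate
6 | 3,3'-bis(trimethylsilyl)-[1,1'-biphenyl]-4,4'-diyl bis(N-isopropylcarbamate) | CC(C)NC(=O)Oc1ccc(cc1[Si](C)(C)C)-c1ccc(OC(=O)NC(C)C)c([Si](C)(C)C)c1 | intermediate
7 | 3,3'-bis(trimethylsilyl)-[1,1'-biphenyl]-4,4'-diyl bis(N-isopropyl-N-trimethylsilylcarbamate) (not isolated) | CC(C)N(C(=O)Oc1ccc(cc1[Si](C)(C)C)-c1ccc(OC(=O)N(C(C)C)[Si](C)(C)C)c([Si](C)(C)C)c1)[Si](C)(C)C | intermediate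
8 | 5,5'-dilithio derivative of 7, Li at the free position ortho to each carbamate oxygen (not isolated) | CC(C)N(C(=O)Oc1c([Li])cc(cc1[Si](C)(C)C)-c1cc([Li])c(OC(=O)N(C(C)C)[Si](C)(C)C)c([Si](C)(C)C)c1)[Si](C)(C)C | intermediate
9 | dilithium bis[aryl(isopropoxy)(pinacolato)borate] ate complex formed from 8 at both lithiated carbons (not isolated) | [Li+].[Li+].CC(C)O[B-]1(OC(C)(C)C(C)(C)O1)c1cc(cc([Si](C)(C)C)c1OC(=O)N(C(C)C)[Si](C)(C)C)-c1cc([Si](C)(C)C)c(OC(=O)N(C(C)C)[Si](C)(C)C)c(c1)[B-]1(OC(C)C)OC(C)(C)C(C)(C)O1 | intermediate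
10 | 3,3'-bis(Bpin)-5,5'-bis(trimethylsilyl)-[1,1'-biphenyl]-4,4'-diyl bis(N-isopropylcarbamate) | CC(C)NC(=O)Oc1c(B2OC(C)(C)C(C)(C)O2)cc(cc1[Si](C)(C)C)-c1cc(B2OC(C)(C)C(C)(C)O2)c(OC(=O)NC(C)C)c([Si](C)(C)C)c1 | intermediate
11 | 3,3'-bis(Bpin)-5,5'-bis(trimethylsilyl)-[1,1'-biphenyl]-4,4'-diol (not isolated) | Oc1c(B2OC(C)(C)C(C)(C)O2)cc(cc1[Si](C)(C)C)-c1cc(B2OC(C)(C)C(C)(C)O2)c(O)c([Si](C)(C)C)c1 | intermediate
12 | 3,3'-bis(Bpin)-5,5'-bis(trimethylsilyl)-[1,1'-biphenyl]-4,4'-diyl bis(trifluoromethanesulfonate) | FC(F)(F)S(=O)(=O)Oc1c(B2OC(C)(C)C(C)(C)O2)cc(cc1[Si](C)(C)C)-c1cc(B2OC(C)(C)C(C)(C)O2)c(OS(=O)(=O)C(F)(F)F)c([Si](C)(C)C)c1 | intermediate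
13 | 3-methylbut-2-enal (prenal) | CC(C)=CC=O | starting material
14 | mono-aryne of 12: triple bond between the former C–OTf and C–SiMe3 carbons of one ring, Bpin next to the former C–OTf carbon, other ring unchanged (not isolated) | CC1(C)OB(OC1(C)C)C1=CC(=CC#C1)-c1cc(B2OC(C)(C)C(C)(C)O2)c(OS(=O)(=O)C(F)(F)F)c([Si](C)(C)C)c1 | intermediate
15 | racemic 2-(2-methylprop-1-enyl)-2H-benzo[b]oxete from 14, oxete O on the carbon next to C–Bpin, other ring unchanged (not isolated) | CC(C)=CC1Oc2c1cc(cc2B1OC(C)(C)C(C)(C)O1)-c1cc(B2OC(C)(C)C(C)(C)O2)c(OS(=O)(=O)C(F)(F)F)c([Si](C)(C)C)c1 | intermediate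
16 | (Z)-o-quinone methide from 15: 2-Bpin-6-(3-methylbut-2-enylidene)cyclohexa-2,4-dienone carrying the unchanged aryl ring at C4 (not isolated) | CC(C)=C/C=C1/C=C(C=C(B2OC(C)(C)C(C)(C)O2)C1=O)-c1cc(B2OC(C)(C)C(C)(C)O2)c(OS(=O)(=O)C(F)(F)F)c([Si](C)(C)C)c1 | intermediate
17 | mono-chromene: 2-Bpin-4-(2,2-dimethyl-8-Bpin-2H-chromen-6-yl)-6-(trimethylsilyl)phenyl trifluoromethanesulfonate (not isolated) | CC1(C)C=Cc2cc(cc(B3OC(C)(C)C(C)(C)O3)c2O1)-c1cc(B2OC(C)(C)C(C)(C)O2)c(OS(=O)(=O)C(F)(F)F)c([Si](C)(C)C)c1 | intermediate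
18 | aryne of 17 on the second ring, Bpin next to the former C–OTf carbon (not isolated) | CC1(C)C=Cc2cc(cc(B3OC(C)(C)C(C)(C)O3)c2O1)C1=CC#CC(B2OC(C)(C)C(C)(C)O2)=C1 | intermediate
19 | racemic benzoxete on the second ring, first ring already a chromene (not isolated) | CC(C)=CC1Oc2c1cc(cc2B1OC(C)(C)C(C)(C)O1)-c1cc(B2OC(C)(C)C(C)(C)O2)c2OC(C)(C)C=Cc2c1 | intermediate
20 | (Z)-o-quinone methide on the second ring, first ring already a chromene (not isolated) | CC(C)=C/C=C1/C=C(C=C(B2OC(C)(C)C(C)(C)O2)C1=O)-c1cc(B2OC(C)(C)C(C)(C)O2)c2OC(C)(C)C=Cc2c1 | intermediate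
21 | 2,2,2',2'-tetramethyl-8,8'-bis(Bpin)-2H,2'H-6,6'-bichromene | CC1(C)C=Cc2cc(cc(B3OC(C)(C)C(C)(C)O3)c2O1)-c1cc(B2OC(C)(C)C(C)(C)O2)c2OC(C)(C)C=Cc2c1 | intermediate
22 | prenyl bromide (1-bromo-3-methylbut-2-ene) | CC(C)=CCBr | starting material
23 | 2,2,2',2'-tetramethyl-8-(3-methylbut-2-en-1-yl)-8'-(Bpin)-2H,2'H-6,6'-bichromene | CC(C)=CCc1cc(cc2C=CC(C)(C)Oc12)-c1cc(B2OC(C)(C)C(C)(C)O2)c2OC(C)(C)C=Cc2c1 | intermediate
24 | 2,2,2',2'-tetramethyl-8'-(3-methylbut-2-en-1-yl)-2H,2'H-[6,6'-bichromen]-8-ol | CC(C)=CCc1cc(-c2cc(O)c3c(c2)C=CC(C)(C)O3)cc2c1OC(C)(C)C=C2 | target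

**Step count and risks**

Total steps: 7. Longest linear sequence: 7 steps (from 1).

Steps most likely to fail:

1. Step 5 (Proposed new method). What may go wrong: the carbonyl oxygen adds at C4a instead of C8a if boryl control is weak; fluoride attacks boron, causing boron loss or an alternative elimination; ene or oligomerization pathways of the aryne outrun the [2+2]; the second annulation stalls.
Fallback with known chemistry, from 1 back to 21: twofold ortho-bromination of 1 (Br2, AcOH) should give 3,3'-dibromo-[1,1'-biphenyl]-4,4'-diol F1. O-Alkylation with 3-chloro-3-methylbut-1-yne (K2CO3, KI, CuCl cat., acetone, 60 °C) gives 3,3'-dibromo-4,4'-bis[(2-methylbut-3-yn-2-yl)oxy]-1,1'-biphenyl F2. Heating (N,N-diethylaniline, 190 °C) triggers on each ring the aromatic propargyl Claisen rearrangement, [1,5]-H shift and oxa-6π closure to 8,8'-dibromo-2,2,2',2'-tetramethyl-2H,2'H-6,6'-bichromene F3. Twofold Miyaura borylation (B2pin2, PdCl2(dppf), KOAc, dioxane, 90 °C) returns to 21. The pyran rings are then built through C4–C4a and O1–C2, so no aryne orientation is involved.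

2. Step 6. What may go wrong: coupling at both boronates, transfer of the branched (1,1-dimethylallyl) terminus, and difficult separation of three non-polar products.
Fallback, from 21 back to 24: the order of the two boron conversions is inverted. Sub-stoichiometric Me3NO (0.6 equiv, THF) should convert 21 into 2,2,2',2'-tetramethyl-8'-(Bpin)-2H,2'H-[6,6'-bichromen]-8-ol F4, which differs sharply in polarity and acidity from recovered 21 and from any doubly oxidized material. Silylation (TIPSCl, imidazole, DMF) gives the triisopropylsilyl ether of F4 F5. Suzuki–Miyaura prenylation, now with excess 22 (Pd(PPh3)4, K2CO3, THF/H2O), can be driven to completion to the triisopropylsilyl ether of 24 F6. TBAF (THF, 0 °C) removes the silyl group to give 24.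

3. Step 3. What may go wrong: incomplete lithiation of both rings, anionic ortho-Fries migration of the carbamoyl group onto the lithiated carbon, or loss of boron during the acidic work-up.
Fallback, from 1 back to 12 (replaces steps 1 to 4): exhaustive ortho-bromination of 1 (Br2, AcOH) should give 3,3',5,5'-tetrabromo-[1,1'-biphenyl]-4,4'-diol F7. O-Silylation (HMDS, neat, 80 °C) gives 3,3',5,5'-tetrabromo-4,4'-bis(trimethylsilyloxy)-1,1'-biphenyl F8. n-BuLi (2 equiv, THF, −78 → 23 °C) effects one bromine–lithium exchange per ring followed by a retro-Brook 1,3-silyl shift from oxygen to carbon, giving after work-up 3,3'-dibromo-5,5'-bis(trimethylsilyl)-[1,1'-biphenyl]-4,4'-diol F9. Triflation (Tf2O, pyridine, CH2Cl2) gives 3,3'-dibromo-5,5'-bis(trimethylsilyl)-[1,1'-biphenyl]-4,4'-diyl bis(trifluoromethanesulfonate) F10. Twofold Miyaura borylation (B2pin2, PdCl2(dppf), KOAc, dioxane, 80 °C) then leads to 12.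

Further compounds
F1 | step 5 | 3,3'-dibromo-[1,1'-biphenyl]-4,4'-diol | Oc1ccc(cc1Br)-c1ccc(O)c(Br)c1
F2 | step 5 | 3,3'-dibromo-4,4'-bis[(2-methylbut-3-yn-2-yl)oxy]-1,1'-biphenyl | C#CC(C)(C)Oc1ccc(cc1Br)-c1ccc(OC(C)(C)C#C)c(Br)c1
F3 | step 5 | 8,8'-dibromo-2,2,2',2'-tetramethyl-2H,2'H-6,6'-bichromene | CC1(C)C=Cc2cc(cc(Br)c2O1)-c1cc(Br)c2OC(C)(C)C=Cc2c1
F4 | step 6 | 2,2,2',2'-tetramethyl-8'-(Bpin)-2H,2'H-[6,6'-bichromen]-8-ol | CC1(C)C=Cc2cc(cc(O)c2O1)-c1cc(B2OC(C)(C)C(C)(C)O2)c2OC(C)(C)C=Cc2c1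
F5 | step 6 | triisopropylsilyl ether of F4 | CC(C)[Si](Oc1cc(cc2C=CC(C)(C)Oc12)-c1cc(B2OC(C)(C)C(C)(C)O2)c2OC(C)(C)C=Cc2c1)(C(C)C)C(C)C
F6 | step 6 | triisopropylsilyl ether of 24 | CC(C)=CCc1cc(cc2C=CC(C)(C)Oc12)-c1cc(O[Si](C(C)C)(C(C)C)C(C)C)c2OC(C)(C)C=Cc2c1
F7 | step 3 | 3,3',5,5'-tetrabromo-[1,1'-biphenyl]-4,4'-diol | Oc1c(Br)cc(cc1Br)-c1cc(Br)c(O)c(Br)c1
F8 | step 3 | 3,3',5,5'-tetrabromo-4,4'-bis(trimethylsilyloxy)-1,1'-biphenyl | C[Si](C)(C)Oc1c(Br)cc(cc1Br)-c1cc(Br)c(O[Si](C)(C)C)c(Br)c1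
F9 | step 3 | 3,3'-dibromo-5,5'-bis(trimethylsilyl)-[1,1'-biphenyl]-4,4'-diol | Oc1c(Br)cc(cc1[Si](C)(C)C)-c1cc(Br)c(O)c([Si](C)(C)C)c1
F10 | step 3 | 3,3'-dibromo-5,5'-bis(trimethylsilyl)-[1,1'-biphenyl]-4,4'-diyl bis(trifluoromethanesulfonate) | FC(F)(F)S(=O)(=O)Oc1c(Br)cc(cc1[Si](C)(C)C)-c1cc(Br)c(OS(=O)(=O)C(F)(F)F)c([Si](C)(C)C)c1
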